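Ring B is opened retrosynthetically at C7=C8 (olefin metathesis). Everything then rests on removing the C5–C6 bond and one C4–CH3 bond from ring A. The key step puts both back in one operation. Allylcopper attacks C5 of a ring A enone, the carbon that ends up tertiary between quaternary C4 and C10, on the face away from the branched C9 chain on C10. The C3–C4 enolate so defined is then C-methylated, which sets H-5 anti to the C10 methyl group. The precursor is a 2,4-dimethylcyclohex-2-enone whose C10 bears methyl and a CH(CH2OSiPh2t-Bu)(isopropenyl) chain. C9 comes from an auxiliary-controlled alkylation, C10 from a butyrolactone template.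

Key step: step 10

Remarks on the design (all precede the steps)
- **Numbering:** drimane numbering is used for every intermediate: C3 ketone, C4 gem-dimethyl, C5/C10 ring fusion, C9 bearing C11H2O, C8 bearing the vinylic methyl. β is the face of the C10 methyl group.
- **Configuration check:** the target is (5R,9R,10S), with H-5 α, the C10 methyl β and H-9 β, so C11 is α and axial on ring B. The enone precursor must be (9R,10S) and the key-step product (5R,9R,10S). Both map onto the target unchanged.
- **C10:** a stereocentre α to a formyl group is erased as soon as the aldehyde becomes an enamine or enolate. It therefore cannot be carried from a sigmatropic step into a Michael addition, and an open-chain α-branched aldehyde gives no dependable bias for the new quaternary centre. Only C9 is set by a chiral controller here. C10 is then built on a five-membered lactone in which C9 is the neighbouring ring atom.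
- **Order of alkylation:** the target needs the C1–C3 chain trans and the methyl cis to the isopropenyl group on that lactone. Methyl is therefore introduced first and the chain second.
- **O-11 protection:** a tert-butyldiphenylsilyl ether is used instead of a benzyl-type ether. It enlarges the C9 chain and cannot chelate magnesium or copper and so guide the allyl reagent to the wrong face. It is removed with fluoride, without an oxidant.
- **Assumption:** the C3 carbinol carbon formed in step 6 is an epimer mixture that is oxidised away in step 8. The enol silane formed in step 5 has undefined double-bond geometry. Both are drawn without these descriptors.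

Step 1
Reactants: 1 (S)-4-benzyloxazolidin-2-one; 2 3-methylbut-2-enoyl chloride
Product: 4 (S)-4-benzyl-3-(3-methylbut-2-enoyl)oxazolidin-2-one, via N-lithio oxazolidinone 3 (not isolated)
Conditions: n-BuLi, THF, −78 °C; then 2, −78 → 0 °C
Reagents that add atoms: none
Why: N-Acylation of a lithiated oxazolidinone with an acid chloride is the standard entry to Evans imides; no stereocentre is formed or disturbed.

Step 2
Reactants: 4 (S)-4-benzyl-3-(3-methylbut-2-enoyl)oxazolidin-2-one; 5 tert-butyl bromoacetate
Product: 7 tert-butyl (3S)-3-{[(4S)-4-benzyl-2-oxooxazolidin-3-yl]carbonyl}-4-methylpent-4-enoate, via sodium dienolate 6 (not isolated)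
Conditions: NaN(SiMe3)2, THF, −78 °C; then 5, −78 → −40 °C
Reagents that add atoms: none
Why: Evans asymmetric alkylation in its deconjugative variant: removal of a γ-proton gives the sodium-chelated Z-dienolate 6, which reacts with the activated bromide at its α-carbon (C9) on the face opposite the benzyl group, so that C9 is set (3S in 7) by the auxiliary and the double bond moves out to the isopropenyl position (C8).

Step 3
Reactants: 7 tert-butyl (3S)-3-{[(4S)-4-benzyl-2-oxooxazolidin-3-yl]carbonyl}-4-methylpent-4-enoate
Product: 9 (4S)-4-(prop-1-en-2-yl)dihydrofuran-2(3H)-one, via hydroxy ester 8 (not isolated)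
Conditions: LiBH4, H2O (1 equiv), Et2O, 0 °C; crude product, p-TsOH·H2O (5 mol %), CH2Cl2, rt
Reagents that add atoms: none
Why: Reductive cleavage of the imide with LiBH4 leaves the tert-butyl ester and the unactivated alkene alone, and the γ-hydroxy ester 8 then closes to the five-membered lactone by acid-catalysed intramolecular transesterification; after the reduction C9 carries no acidic hydrogen and keeps its configuration.

Step 4
Reactants: 9 (4S)-4-(prop-1-en-2-yl)dihydrofuran-2(3H)-one; 10 iodomethane
Product: 12 (3R,4S)-3-methyl-4-(prop-1-en-2-yl)dihydrofuran-2(3H)-one, via lithium enolate 11 (not isolated)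
Conditions: LiN(i-Pr)2, THF, −78 °C; then 10, −78 → −40 °C
Reagents that add atoms: iodomethane 10, CI
Why: Lactone enolate alkylation: iodomethane enters anti to the neighbouring isopropenyl group to give mainly the trans isomer, but the C10 configuration is irrelevant here because this carbon is made planar again in step 5.

Step 5
Reactants: 12 (3R,4S)-3-methyl-4-(prop-1-en-2-yl)dihydrofuran-2(3H)-one; 13 pent-1-en-3-one (ethyl vinyl ketone)
Product: 17 (3R,4R)-3-methyl-3-(3-oxopentyl)-4-(prop-1-en-2-yl)dihydrofuran-2(3H)-one, via lithium enolate 14 (not isolated), via silyl ketene acetal 15 (not isolated), via enol silane 16 (not isolated)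
Conditions: LiN(i-Pr)2, THF, −78 °C; Me3SiCl, −78 °C → rt; evaporate, pentane, filter; 13, Sc(OTf)3 (5 mol %), CH2Cl2, −78 → −20 °C; 1 M HCl, THF, 0 °C
Reagents that add atoms: none
Why: Mukaiyama–Michael addition: the cyclic silyl ketene acetal 15 has no E/Z ambiguity, is nucleophilic enough to build a quaternary carbon, and meets the Lewis-acid-activated vinyl ketone on the ring face anti to the adjacent isopropenyl group, so that the C1–C3 chain ends trans and the methyl cis to C8, which is the C9/C10 relationship of the target (10R by descriptor in 17).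

Step 6
Reactants: 17 (3R,4R)-3-methyl-3-(3-oxopentyl)-4-(prop-1-en-2-yl)dihydrofuran-2(3H)-one
Product: 18 (2R)-2-[(2R)-1-hydroxy-3-methylbut-3-en-2-yl]-2-methylheptane-1,5-diol (epimers at the secondary carbinol C3)
Conditions: LiAlH4, THF, 0 °C → rt
Reagents that add atoms: none
Why: Exhaustive hydride reduction opens the lactone to the C5/C11 diol and takes the C3 ketone along; the new C3 carbinol centre forms without control and is erased again in step 8.

Step 7
Reactants: 18 (2R)-2-[(2R)-1-hydroxy-3-methylbut-3-en-2-yl]-2-methylheptane-1,5-diol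
Product: 19 (2R)-2-[(2R)-1-(tert-butyldiphenylsilyloxy)-3-methylbut-3-en-2-yl]-2-methylheptane-1,5-diol
Conditions: t-BuPh2SiCl (1.0 equiv), imidazole, CH2Cl2, −20 → 0 °C
Reagents that add atoms: tert-butyldiphenylsilyl chloride, CC(C)(C)[Si](Cl)(c1ccccc1)c1ccccc1
Why: Sterically differentiated monosilylation: the bulky chlorosilane should take the C11 hydroxyl, which hangs on a tertiary carbon, ahead of the neopentyl C5 hydroxyl on quaternary C10 and the secondary C3 hydroxyl; no stereocentre is affected.

Step 8
Reactants: 19 (2R)-2-[(2R)-1-(tert-butyldiphenylsilyloxy)-3-methylbut-3-en-2-yl]-2-methylheptane-1,5-diol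
Product: 20 (2R)-2-[(2R)-1-(tert-butyldiphenylsilyloxy)-3-methylbut-3-en-2-yl]-2-methyl-5-oxoheptanal
Conditions: (COCl)2, DMSO, CH2Cl2, −78 °C; Et3N, −78 → 0 °C
Reagents that add atoms: none
Why: Double Swern oxidation: both hydroxyls are activated at −78 °C before base is added, which avoids a C5/O-3 lactol and its over-oxidation, and the aldehyde formed has a quaternary α-carbon and cannot epimerise.

Step 9
Reactants: 20 (2R)-2-[(2R)-1-(tert-butyldiphenylsilyloxy)-3-methylbut-3-en-2-yl]-2-methyl-5-oxoheptanal
Product: 21 (4S)-4-[(2R)-1-(tert-butyldiphenylsilyloxy)-3-methylbut-3-en-2-yl]-2,4-dimethylcyclohex-2-en-1-one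
Conditions: KOH (0.3 equiv), MeOH–THF, 0 °C → rt
Reagents that add atoms: none
Why: Intramolecular aldol condensation, the ring-closing half of a Robinson annulation: the C5 aldehyde cannot enolise, only the C4 methylene of the ethyl ketone reaches it through a six-membered transition state (C2 would give a four-membered ring), and E1cB loss of water closes ring A as the 2-methyl enone without touching C9 or C10.

Step 10
Reactants: 21 (4S)-4-[(2R)-1-(tert-butyldiphenylsilyloxy)-3-methylbut-3-en-2-yl]-2,4-dimethylcyclohex-2-en-1-one; 22 allylmagnesium bromide; 10 iodomethane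
Product: 25 (3R,4S)-3-allyl-4-[(2R)-1-(tert-butyldiphenylsilyloxy)-3-methylbut-3-en-2-yl]-2,2,4-trimethylcyclohexan-1-one, via silyl enol ether 23 (not isolated), via lithium enolate 24 (not isolated)
Conditions: 22 (3 equiv), CuBr·SMe2 (3 equiv), Me3SiCl (6 equiv), THF, −78 °C; cold aq NaHCO3 wash, evaporate; MeLi (1.1 equiv), THF, 0 °C; 10 (5 equiv), DMPU, −78 → 0 °C
Reagents that add atoms: allylmagnesium bromide 22, C=CC[Mg]Br; iodomethane 10, CI
Why: Allylcopper, made from 22 and CuBr·SMe2, binds the C4=C5 bond of 21 and, with Me3SiCl speeding the transfer and capturing the oxygen, hands its allyl group to C5 to give silyl enol ether 23 instead of the carbonyl adduct that harder allyl metals prefer. MeLi then attacks only the small SiMe3 group and frees lithium enolate 24 with its double bond fixed between C3 and C4, and iodomethane alkylates C4, which completes the gem-dimethyl carbon and creates no stereocentre there. The closest known reaction type is the chlorosilane-assisted copper conjugate addition to 4,4-disubstituted cyclohexenones followed by C-alkylation of the regenerated, regiodefined enolate; no ring is closed. The single new stereocentre, C5, is controlled by quaternary C10: axial attack runs through the half-chair that holds the branched C9 chain pseudoaxial and comes from the opposite face, past the methyl group, so that C6 ends trans to C9 and cis to the C10 methyl group and H-5 is α (5R), the arrangement a trans-fused ring B needs. The step needs 1,4- over 1,2-selectivity (soft neutral copper reagent plus Me3SiCl), facial selectivity (size gap between CH3 and the CH(CH2OSiPh2t-Bu)(isopropenyl) chain, whose hindered silyl ether cannot chelate magnesium or copper and steer the reagent to its own face) and C4- over C2-methylation (the enolate is generated aprotically from 23 and met by excess iodomethane before proton transfer can move it).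

Step 11
Reactants: 25 (3R,4S)-3-allyl-4-[(2R)-1-(tert-butyldiphenylsilyloxy)-3-methylbut-3-en-2-yl]-2,2,4-trimethylcyclohexan-1-one
Product: 26 (4aS,5R,8aR)-5-[(tert-butyldiphenylsilyloxy)methyl]-1,1,4a,6-tetramethyl-3,4,4a,5,8,8a-hexahydronaphthalen-2(1H)-one
Conditions: second-generation Grubbs catalyst (5 mol %), CH2Cl2 (5 mM), 40 °C
Reagents that add atoms: none
Why: Ring-closing metathesis: the ruthenium carbene loads on the monosubstituted allyl alkene and closes on the 1,1-disubstituted isopropenyl alkene, which is possible because C6 and C9 are trans-diequatorial neighbours on ring A, giving six-membered ring B with its trisubstituted C7=C8 bond; all three stereocentres are spectators.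

Step 12
Reactants: 26 (4aS,5R,8aR)-5-[(tert-butyldiphenylsilyloxy)methyl]-1,1,4a,6-tetramethyl-3,4,4a,5,8,8a-hexahydronaphthalen-2(1H)-one
Product: 27 (4aS,5R,8aR)-5-(hydroxymethyl)-1,1,4a,6-tetramethyl-3,4,4a,5,8,8a-hexahydronaphthalen-2(1H)-one
Conditions: Bu4NF, AcOH (1:1), THF, rt
Reagents that add atoms: none
Why: Fluoride-induced silyl ether cleavage, buffered with acetic acid so that the C3 ketone never meets a basic medium; no stereocentre is involved.

Step 13
Reactants: 27 (4aS,5R,8aR)-5-(hydroxymethyl)-1,1,4a,6-tetramethyl-3,4,4a,5,8,8a-hexahydronaphthalen-2(1H)-one; 28 umbelliferone (7-hydroxy-2H-chromen-2-one)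
Product: 29 7-{[(1R,4aR,8aS)-2,5,5,8a-tetramethyl-6-oxo-1,4,4a,5,6,7,8,8a-octahydronaphthalen-1-yl]methoxy}-2H-chromen-2-one (target CNP0262399.7)
Conditions: PPh3, DIAD, THF, 0 °C → rt
Reagents that add atoms: none
Why: Mitsunobu etherification: the acidic 7-hydroxyl of umbelliferone protonates the betaine and its phenoxide displaces the oxyphosphonium group at primary C11, so no stereocentre is affected and the ketone, the alkene and the coumarin lactone are left alone.

Compound list
1 | (S)-4-benzyloxazolidin-2-one | O=C1N[C@@H](Cc2ccccc2)CO1 | starting material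
2 | 3-methylbut-2-enoyl chloride | CC(C)=CC(=O)Cl | starting material
3 | N-lithio-(S)-4-benzyloxazolidin-2-one | O=C1N([Li])[C@@H](Cc2ccccc2)CO1 | intermediate
4 | (S)-4-benzyl-3-(3-methylbut-2-enoyl)oxazolidin-2-one | CC(C)=CC(=O)N1[C@@H](Cc2ccccc2)COC1=O | intermediate
5 | tert-butyl bromoacetate | CC(C)(C)OC(=O)CBr | starting material
6 | sodium (Z)-dienolate of 4 | C=C(C)/C=C(\O[Na])N1[C@@H](Cc2ccccc2)COC1=O | intermediate
7 | tert-butyl (3S)-3-{[(4S)-4-benzyl-2-oxooxazolidin-3-yl]carbonyl}-4-methylpent-4-enoate | CC(C)(C)OC(=O)C[C@@H](C(C)=C)C(=O)N1[C@@H](Cc2ccccc2)COC1=O | intermediate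
8 | tert-butyl (3S)-3-(hydroxymethyl)-4-methylpent-4-enoate | CC(C)(C)OC(=O)C[C@@H](C(C)=C)CO | intermediate
9 | (4S)-4-(prop-1-en-2-yl)dihydrofuran-2(3H)-one | O=C1OC[C@H](C(C)=C)C1 | intermediate
10 | iodomethane | CI | starting material
11 | lithium enolate of 9 (C9 unchanged) | C=C(C)[C@H]1COC(O[Li])=C1 | intermediate
12 | (3R,4S)-3-methyl-4-(prop-1-en-2-yl)dihydrofuran-2(3H)-one (trans) | O=C1OC[C@H](C(C)=C)[C@H]1C | intermediate
13 | pent-1-en-3-one (ethyl vinyl ketone) | CCC(=O)C=C | starting material
14 | lithium enolate of 12 (C9 unchanged) | C=C(C)[C@H]1COC(O[Li])=C1C | intermediate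
15 | 3-methyl-4-(prop-1-en-2-yl)-2-(trimethylsilyloxy)-4,5-dihydrofuran (C9 unchanged) | C=C(C)[C@H]1COC(O[Si](C)(C)C)=C1C | intermediate
16 | trimethylsilyl enol ether (C2=C3, geometry undefined) of 17 | O=C1OC[C@H](C(C)=C)[C@@]1(C)CC=C(CC)O[Si](C)(C)C | intermediate
17 | (3R,4R)-3-methyl-3-(3-oxopentyl)-4-(prop-1-en-2-yl)dihydrofuran-2(3H)-one | O=C1OC[C@H](C(C)=C)[C@@]1(C)CCC(=O)CC | intermediate
18 | (2R)-2-[(2R)-1-hydroxy-3-methylbut-3-en-2-yl]-2-methylheptane-1,5-diol (C3 carbinol epimers) | CCC(O)CC[C@@](C)(CO)[C@H](CO)C(C)=C | intermediate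
19 | (2R)-2-[(2R)-1-(tert-butyldiphenylsilyloxy)-3-methylbut-3-en-2-yl]-2-methylheptane-1,5-diol | CCC(O)CC[C@@](C)(CO)[C@H](CO[Si](c1ccccc1)(c1ccccc1)C(C)(C)C)C(C)=C | intermediate
20 | (2R)-2-[(2R)-1-(tert-butyldiphenylsilyloxy)-3-methylbut-3-en-2-yl]-2-methyl-5-oxoheptanal | CCC(=O)CC[C@@](C)(C=O)[C@H](CO[Si](c1ccccc1)(c1ccccc1)C(C)(C)C)C(C)=C | intermediate
21 | (4S)-4-[(2R)-1-(tert-butyldiphenylsilyloxy)-3-methylbut-3-en-2-yl]-2,4-dimethylcyclohex-2-en-1-one (9R,10S; key-step precursor) | CC1=C[C@](C)(CCC1=O)[C@H](CO[Si](c2ccccc2)(c2ccccc2)C(C)(C)C)C(C)=C | intermediate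
22 | allylmagnesium bromide | C=CC[Mg]Br | starting material
23 | C3–C4 trimethylsilyl enol ether of the 5-allyl ketone (5R,9R,10S) | C=CC[C@H]1C(C)=C(O[Si](C)(C)C)CC[C@]1(C)[C@H](CO[Si](c2ccccc2)(c2ccccc2)C(C)(C)C)C(C)=C | intermediate
24 | C3–C4 lithium enolate of the 5-allyl ketone (5R,9R,10S) | C=CC[C@H]1C(C)=C(O[Li])CC[C@]1(C)[C@H](CO[Si](c2ccccc2)(c2ccccc2)C(C)(C)C)C(C)=C | intermediate
25 | (3R,4S)-3-allyl-4-[(2R)-1-(tert-butyldiphenylsilyloxy)-3-methylbut-3-en-2-yl]-2,2,4-trimethylcyclohexan-1-one (5R,9R,10S; key-step product) | C=CC[C@H]1C(C)(C)C(=O)CC[C@]1(C)[C@H](CO[Si](c2ccccc2)(c2ccccc2)C(C)(C)C)C(C)=C | intermediate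
26 | (4aS,5R,8aR)-5-[(tert-butyldiphenylsilyloxy)methyl]-1,1,4a,6-tetramethyl-3,4,4a,5,8,8a-hexahydronaphthalen-2(1H)-one | CC1=CC[C@H]2C(C)(C)C(=O)CC[C@]2(C)[C@@H]1CO[Si](c3ccccc3)(c3ccccc3)C(C)(C)C | intermediate
27 | (4aS,5R,8aR)-5-(hydroxymethyl)-1,1,4a,6-tetramethyl-3,4,4a,5,8,8a-hexahydronaphthalen-2(1H)-one | CC1=CC[C@H]2C(C)(C)C(=O)CC[C@]2(C)[C@@H]1CO | intermediate
28 | umbelliferone (7-hydroxy-2H-chromen-2-one) | Oc1ccc2ccc(=O)oc2c1 | starting material
29 | 7-{[(1R,4aR,8aS)-2,5,5,8a-tetramethyl-6-oxo-1,4,4a,5,6,7,8,8a-octahydronaphthalen-1-yl]methoxy}-2H-chromen-2-one | CC1=CC[C@H]2C(C)(C)C(=O)CC[C@]2(C)[C@@H]1COc1ccc2ccc(=O)oc2c1 | target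

Total step count: 13.
Longest linear sequence: 13 steps (1 → 29). The other inputs (2, 5, 10, 13, 22, 28) are bought.

Steps most likely to fail

1. **Step 10.** Three things can go wrong:
   - the allyl nucleophile may attack the C3 carbonyl instead of the hindered C5;
   - the facial bias at C5 may be too small;
   - proton transfer in the crowded enolate may outrun C-methylation.

   The fallback sets out from 21 and returns at 25. Reagent 22 is added on purpose to the carbonyl group (CeCl3, THF, −78 °C) and the two carbinol epimers are separated. The epimer with the allyl group on the β face, (1S,4S)-1-allyl-4-[(2R)-1-(tert-butyldiphenylsilyloxy)-3-methylbut-3-en-2-yl]-2,4-dimethylcyclohex-2-en-1-ol F1, is deprotonated with KH and 18-crown-6 in THF to its potassium alkoxide F2. An anionic oxy-Cope rearrangement then moves the allyl group suprafacially from C3 to C5 on that same face and gives the potassium C3–C4 enolate F3. This is quenched in the same flask with iodomethane 10 to give 25. The configuration at C5 is then fixed by the choice of carbinol epimer, not by an intermolecular approach.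

2. **Step 13.** Substitution at C11 may be slow, because C11 is axial on ring B and lies next to quaternary C10. Loss of the allylic H-9 from the activated alcohol (elimination towards a diene) may then take over. The fallback sets out from 27 and returns at 29. The ether is made from the other side by forming the aryl–oxygen bond in a palladium-catalysed C–O cross-coupling of alcohol 27 with commercial 7-bromocoumarin ([(allyl)PdCl]2, RockPhos, Cs2CO3, toluene, 90 °C). C11 is never an electrophile, so neither its shielding nor elimination matters. No new compound is made on the way (F0).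

3. **Step 7.** Site selectivity between the C11 and C5 hydroxyls may be poor, or the silyl group may migrate between them. The fallback sets out from 17 and returns at 19, and it distinguishes the two oxygens by function instead of by size. Lactone 17 is saponified (LiOH, THF–H2O) to the lithium hydroxy carboxylate F4. The dried salt is silylated on both oxygens (t-BuPh2SiCl, imidazole, DMF) to the silyl ether silyl ester F5. The labile silyl ester alone is cleaved (K2CO3, MeOH–H2O) to the silyloxy keto acid F6. LiAlH4 in THF at 0 °C reduces the acid and the ketone to give 19.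

Further compounds
F1 | step 10 | (1S,4S)-1-allyl-4-[(2R)-1-(tert-butyldiphenylsilyloxy)-3-methylbut-3-en-2-yl]-2,4-dimethylcyclohex-2-en-1-ol | C=CC[C@@]1(O)CC[C@@](C)(C=C1C)[C@H](CO[Si](c2ccccc2)(c2ccccc2)C(C)(C)C)C(C)=C
F2 | step 10 | potassium alkoxide of F1 | C=CC[C@@]1(O[K])CC[C@@](C)(C=C1C)[C@H](CO[Si](c2ccccc2)(c2ccccc2)C(C)(C)C)C(C)=C
F3 | step 10 | C3–C4 potassium enolate of the 5-allyl ketone (5R,9R,10S) | C=CC[C@H]1C(C)=C(O[K])CC[C@]1(C)[C@H](CO[Si](c2ccccc2)(c2ccccc2)C(C)(C)C)C(C)=C
F0 | step 13 | none | none
F4 | step 7 | lithium (2R)-2-[(2R)-1-hydroxy-3-methylbut-3-en-2-yl]-2-methyl-5-oxoheptanoate | CCC(=O)CC[C@@](C)(C(=O)[O-])[C@H](CO)C(C)=C.[Li+]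
F5 | step 7 | tert-butyldiphenylsilyl (2R)-2-[(2R)-1-(tert-butyldiphenylsilyloxy)-3-methylbut-3-en-2-yl]-2-methyl-5-oxoheptanoate | CCC(=O)CC[C@@](C)(C(=O)O[Si](c1ccccc1)(c1ccccc1)C(C)(C)C)[C@H](CO[Si](c1ccccc1)(c1ccccc1)C(C)(C)C)C(C)=C
F6 | step 7 | (2R)-2-[(2R)-1-(tert-butyldiphenylsilyloxy)-3-methylbut-3-en-2-yl]-2-methyl-5-oxoheptanoic acid | CCC(=O)CC[C@@](C)(C(=O)O)[C@H](CO[Si](c1ccccc1)(c1ccccc1)C(C)(C)C)C(C)=C
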